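**Strategy.** Labdane numbering is used throughout. Everything rests on disconnecting the ring-fusion bond C5–C10, shared by rings A and B. The C9 carbinol is traced back to a C9 ketone, which makes the quaternary C10 an enolate carbon, while C5, flanked by quaternary C4 (no γ-hydrogen), is the β-carbon of an enal (C5=C6–C7HO). One base-mediated operation on an acyclic keto-enal closes ring A by a C10-to-C5 Michael addition and ring B by aldol condensation of C8 onto C7, giving the trans-decalin enone; C5 and C10 follow from the single C3 stereocentre. The precursor is an open-chain (S)-silyloxy keto-enal built from pentan-3-one in five steps.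

Key step: step 6

Remark: cyclic compounds are described with labdane numbering and α/β descriptors (β = face of the C10 methyl). The methine that becomes C10 is carried as a mixture of epimers (compounds 4–8 and 10) until step 6, where it passes through an enolate.

**Step 1**
Reactants: 1 pentan-3-one; 2 2-(2-bromoethyl)-1,3-dioxolane
Product: 4 6-(1,3-dioxolan-2-yl)-4-methylhexan-3-one (racemic), via lithium enolate 3 (not isolated)
Conditions: LiN(i-Pr)2, THF, −78 °C; then 2, DMPU, NaI (cat.), −78 °C → rt
Reagents that add atoms: none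
Why: Kinetic lithium enolate alkylation (SN2) of a symmetrical ketone with a primary bromide, with DMPU and iodide catalysis offsetting the low reactivity of the β-acetal bromide; the new stereocentre is inconsequential.

**Step 2**
Reactants: 4 6-(1,3-dioxolan-2-yl)-4-methylhexan-3-one
Product: 5 4-methyl-5-oxoheptanal (racemic)
Conditions: 1 M HCl, THF, 0 °C → rt; used at once
Reagents that add atoms: water, O
Why: Acid-catalysed acetal hydrolysis under mild conditions that limit intramolecular aldol cyclisation of the 1,5-keto aldehyde.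

**Step 3**
Reactants: 5 4-methyl-5-oxoheptanal
Product: 7 (7S)-7-hydroxy-4,8,8-trimethyldec-9-en-3-one, via borinate ester 6 (not isolated)
Conditions: (+)-Ipc2BOMe (from (−)-α-pinene), Me2C=CHCH2MgCl, Et2O, −78 → 0 °C; then 5, −78 °C; then NaOAc (aq), 30% H2O2, 0 °C → rt
Reagents that add atoms: B-prenyldiisopinocampheylborane (from (−)-α-pinene), CC(C)=CCB([C@@H]1[C@@H](C)[C@@H]2C[C@H](C1)C2(C)C)[C@@H]1[C@@H](C)[C@@H]2C[C@H](C1)C2(C)C
Why: Brown asymmetric prenylboration, in which the γ-carbon of the prenyl group adds to the aldehyde through a chair six-membered transition state (the ketone is inert at −78 °C) and the isopinocampheyl groups direct attack to the Re face, setting the future C3 as S with the gem-dimethyl carbon C4 and the C5=C6 vinyl group in place.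

**Step 4**
Reactants: 7 (7S)-7-hydroxy-4,8,8-trimethyldec-9-en-3-one
Product: 8 (7S)-7-[(tert-butyldimethylsilyl)oxy]-4,8,8-trimethyldec-9-en-3-one
Conditions: TBSOTf, 2,6-lutidine, CH2Cl2, −78 → 0 °C
Reagents that add atoms: tert-butyldimethylsilyl triflate, CC(C)(C)[Si](C)(C)OS(=O)(=O)C(F)(F)F
Why: Silyl triflate silylation of the hindered neopentyl secondary alcohol, which leaves the ketone untouched at low temperature and blocks alkoxide-triggered vinylogous retro-aldol cleavage in step 6.

**Step 5**
Reactants: 8 (7S)-7-[(tert-butyldimethylsilyl)oxy]-4,8,8-trimethyldec-9-en-3-one; 9 (E)-but-2-enal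
Product: 10 (2E,5S)-5-[(tert-butyldimethylsilyl)oxy]-4,4,8-trimethyl-9-oxoundec-2-enal
Conditions: 9 (5 equiv), second-generation Hoveyda–Grubbs catalyst [RuCl2(H2IMes)(=CH-C6H4-2-O-i-Pr)] (5 mol %), CH2Cl2, 40 °C
Reagents that add atoms: none
Why: Olefin cross-metathesis between a vinyl group on a quaternary carbon, which does not homodimerise, and an electron-poor enal partner, giving the E-enal under thermodynamic control.

**Step 6**
Reactants: 10 (2E,5S)-5-[(tert-butyldimethylsilyl)oxy]-4,4,8-trimethyl-9-oxoundec-2-enal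
Product: 13 3β-TBSO-4,4,8,10β-tetramethyl-5α-decal-7-en-9-one (trans-fused enone), via Michael adduct 11 (not isolated), via aldol 12 (not isolated)
Conditions: t-BuOK (0.5 equiv), t-BuOH/THF 1:4 (0.01 M), 0 → 45 °C
Reagents that add atoms: none
Why: Catalytic t-BuOK equilibrates the ketone enolates of 10, and only the more substituted C10 enolate can reach the enal β-carbon C5, adding in a 6-(enolexo)-exo-trig Michael reaction that forms C5–C10 and closes ring A to give 11. The unmasked C7 aldehyde is then attacked by the C8 enolate, the only enolisable position left on the C9 ketone, in a 6-(enolendo)-exo-trig aldol addition that closes ring B (12), and E1cB loss of water gives enone 13. The closest known reaction type is the Robinson annulation (Michael addition, then aldol condensation), here run intramolecularly so that both rings form from an open chain. C5 and C10 are set in the Michael step by a chair transition state for ring A in which the C3 silyloxy group, the enal arm on C5 and the bulkier enolate branch (C9) on C10 are all equatorial, which leaves the C10 methyl axial and anti to H5 and so should give the trans ring fusion (5α-H, 10β-CH3) relayed from C3. The step needs C10-over-C8 regioselectivity, secured because the C8 enolate could only close an eight-membered ring, and intramolecular over intermolecular aldehyde reactions, secured by high dilution and by quaternary C4, which leaves the enal without γ-hydrogens. The Michael addition is reversible, and irreversible dehydration to the conjugated enone drains the equilibrium.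

**Step 7**
Reactants: 13 3β-TBSO-4,4,8,10β-tetramethyl-5α-decal-7-en-9-one
Product: 15 3β-TBSO-4,4,8α,10β-tetramethyl-5α-decalin-9-one, via 8β-methyl ketone 14 (not isolated)
Conditions: H2 (1 atm), Pd/C, EtOAc, rt; filter; then NaOMe (cat.), MeOH, rt
Reagents that add atoms: none
Why: Heterogeneous hydrogenation of the conjugated C7=C8 bond, followed by base equilibration through the C9 enolate, which places the C8 methyl equatorial (8α), clear of the 1,3-diaxial interaction with the C10 methyl.

**Step 8**
Reactants: 15 3β-TBSO-4,4,8α,10β-tetramethyl-5α-decalin-9-one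
Product: 16 3β-TBSO-4,4,8α,10β-tetramethyl-9-methylidene-5α-decalin
Conditions: Ph3PCH3Br, t-BuOK, toluene, 90 °C
Reagents that add atoms: methylenetriphenylphosphorane, C=P(c1ccccc1)(c1ccccc1)c1ccccc1
Why: Wittig methylenation under the forcing alkoxide/hot toluene conditions used for hindered enolisable ketones; C8 remains in its thermodynamic configuration.

**Step 9**
Reactants: 16 3β-TBSO-4,4,8α,10β-tetramethyl-9-methylidene-5α-decalin
Product: 17 3β-TBSO-9α,11-epoxy-4,4,8α,10β-tetramethyl-5α-decalin (spiro-oxirane, oxygen α, C11 β)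
Conditions: mCPBA, NaHCO3, CH2Cl2, 0 °C
Reagents that add atoms: 3-chloroperoxybenzoic acid, OOC(=O)c1cccc(Cl)c1
Why: Prilezhaev epoxidation of the exocyclic alkene from the α face (axial attack), the β face being shielded by the adjacent axial C10 methyl, which places the C9 oxygen α.

**Step 10**
Reactants: 17 3β-TBSO-9α,11-epoxy-4,4,8α,10β-tetramethyl-5α-decalin
Product: 18 3β-TBSO-4,4,8α,10β-tetramethyl-9β-vinyl-5α-decalin-9α-ol
Conditions: Me3SI, n-BuLi, THF, −10 °C → rt
Reagents that add atoms: dimethylsulfonium methylide, [CH2-][S+](C)C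
Why: One-carbon homologation of an epoxide to an allylic alcohol with excess sulfonium ylide, by SN2 opening at the CH2 terminus (C11) and ylide-mediated syn-elimination of dimethyl sulfide, which leaves the C9–O bond and hence the 9α-oxygen configuration untouched.

**Step 11**
Reactants: 18 3β-TBSO-4,4,8α,10β-tetramethyl-9β-vinyl-5α-decalin-9α-ol
Product: 19 4,4,8α,10β-tetramethyl-9β-vinyl-5α-decalin-3β,9α-diol
Conditions: TBAF, THF, 60 °C
Reagents that add atoms: none
Why: Fluoride-mediated desilylation of the hindered secondary silyl ether under basic conditions that the tertiary allylic alcohol tolerates.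

**Step 12**
Reactants: 19 4,4,8α,10β-tetramethyl-9β-vinyl-5α-decalin-3β,9α-diol; 20 4-bromofuran-2(5H)-one
Product: 22 3β,9α-dihydroxylabd-13-en-15,16-olide, via B-alkyl-9-BBN adduct 21 (not isolated)
Conditions: 9-BBN dimer (excess), THF, 0 °C → rt; then K3PO4 (aq), 20, Pd(dppf)Cl2 (10 mol %), AsPh3, DMF, rt
Reagents that add atoms: none
Why: Anti-Markovnikov hydroboration of the vinyl group followed by B-alkyl Suzuki–Miyaura coupling with the β-bromobutenolide forms C12–C13 under mild base at room temperature, which limits lactone opening and oxa-Michael closure of the 9-hydroxyl onto C13.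

**Step 13**
Reactants: 22 3β,9α-dihydroxylabd-13-en-15,16-olide
Product: 23 3β-acetoxy-9α-hydroxylabd-13-en-15,16-olide (CNP0578261.2)
Conditions: Ac2O, pyridine, rt
Reagents that add atoms: acetic anhydride, CC(=O)OC(C)=O
Why: Acylation of the equatorial secondary C3 alcohol, which should be selective because the axial tertiary C9 alcohol beside quaternary C10 is unreactive under these conditions.

**Compound list**

1 | pentan-3-one | CCC(=O)CC | starting material
2 | 2-(2-bromoethyl)-1,3-dioxolane | BrCCC1OCCO1 | starting material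
3 | lithium pent-2-en-3-olate (E/Z mixture) | [Li+].CC=C([O-])CC | intermediate (not isolated)
4 | 6-(1,3-dioxolan-2-yl)-4-methylhexan-3-one (racemic) | CCC(=O)C(C)CCC1OCCO1 | intermediate
5 | 4-methyl-5-oxoheptanal (racemic) | CCC(=O)C(C)CCC=O | intermediate
6 | diisopinocampheylborinate ester of 7 | CCC(=O)C(C)CC[C@H](OB([C@@H]1[C@@H](C)[C@@H]2C[C@H](C1)C2(C)C)[C@@H]1[C@@H](C)[C@@H]2C[C@H](C1)C2(C)C)C(C)(C)C=C | intermediate (not isolated)
7 | (7S)-7-hydroxy-4,8,8-trimethyldec-9-en-3-one (C4 epimers) | CCC(=O)C(C)CC[C@H](O)C(C)(C)C=C | intermediate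
8 | (7S)-7-[(tert-butyldimethylsilyl)oxy]-4,8,8-trimethyldec-9-en-3-one (C4 epimers) | CCC(=O)C(C)CC[C@H](O[Si](C)(C)C(C)(C)C)C(C)(C)C=C | intermediate
9 | (E)-but-2-enal | C/C=C/C=O | starting material
10 | (2E,5S)-5-[(tert-butyldimethylsilyl)oxy]-4,4,8-trimethyl-9-oxoundec-2-enal (C8 epimers) | CCC(=O)C(C)CC[C@H](O[Si](C)(C)C(C)(C)C)C(C)(C)/C=C/C=O | intermediate
11 | ring A keto aldehyde: 2-[3β-TBSO-4,4,10β-trimethyl-10α-propanoylcyclohex-5β-yl]acetaldehyde (5α-H) | CC(C)(C)[Si](C)(C)O[C@H]1CC[C@@](C(=O)CC)(C)[C@@H](CC=O)C1(C)C | intermediate (not isolated)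
12 | 3β-TBSO-7-hydroxy-4,4,8,10β-tetramethyl-5α-decalin-9-one (C7, C8 mixture) | CC(C)(C)[Si](C)(C)O[C@H]1CC[C@@]2(C)[C@@H](CC(O)C(C)C2=O)C1(C)C | intermediate (not isolated)
13 | 3β-TBSO-4,4,8,10β-tetramethyl-5α-decal-7-en-9-one | CC(C)(C)[Si](C)(C)O[C@H]1CC[C@@]2(C)[C@@H](CC=C(C)C2=O)C1(C)C | intermediate
14 | 3β-TBSO-4,4,8β,10β-tetramethyl-5α-decalin-9-one | CC(C)(C)[Si](C)(C)O[C@H]1CC[C@@]2(C)[C@@H](CC[C@H](C)C2=O)C1(C)C | intermediate (not isolated)
15 | 3β-TBSO-4,4,8α,10β-tetramethyl-5α-decalin-9-one | CC(C)(C)[Si](C)(C)O[C@H]1CC[C@@]2(C)[C@@H](CC[C@@H](C)C2=O)C1(C)C | intermediate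
16 | 3β-TBSO-4,4,8α,10β-tetramethyl-9-methylidene-5α-decalin | CC(C)(C)[Si](C)(C)O[C@H]1CC[C@@]2(C)[C@@H](CC[C@@H](C)C2=C)C1(C)C | intermediate
17 | 3β-TBSO-9α,11-epoxy-4,4,8α,10β-tetramethyl-5α-decalin | CC(C)(C)[Si](C)(C)O[C@H]1CC[C@@]2(C)[C@@H](CC[C@@H](C)[C@]2(O3)C3)C1(C)C | intermediate
18 | 3β-TBSO-4,4,8α,10β-tetramethyl-9β-vinyl-5α-decalin-9α-ol | CC(C)(C)[Si](C)(C)O[C@H]1CC[C@@]2(C)[C@@H](CC[C@@H](C)[C@]2(O)C=C)C1(C)C | intermediate
19 | 4,4,8α,10β-tetramethyl-9β-vinyl-5α-decalin-3β,9α-diol | O[C@H]1CC[C@@]2(C)[C@@H](CC[C@@H](C)[C@]2(O)C=C)C1(C)C | intermediate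
20 | 4-bromofuran-2(5H)-one | O=C1OCC(Br)=C1 | starting material
21 | B-alkyl-9-BBN adduct of 19 (boron on C12) | O[C@H]1CC[C@@]2(C)[C@@H](CC[C@@H](C)[C@]2(O)CCB3C4CCCC3CCC4)C1(C)C | intermediate (not isolated)
22 | 3β,9α-dihydroxylabd-13-en-15,16-olide | O[C@H]1CC[C@@]2(C)[C@@H](CC[C@@H](C)[C@]2(O)CCC2=CC(=O)OC2)C1(C)C | intermediate
23 | 3β-acetoxy-9α-hydroxylabd-13-en-15,16-olide (CNP0578261.2) | CC(=O)O[C@H]1CC[C@@]2(C)[C@@H](CC[C@@H](C)[C@]2(O)CCC2=CC(=O)OC2)C1(C)C | target

**Step count.** Total: 13 steps. Longest linear sequence: 13 steps (the route is fully linear).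

**Steps most likely to fail**

1. Step 6 (key step). The Michael addition at C5, a neopentyl β-carbon that ends up between two fully substituted carbons, may be slow and reversible, so that intermolecular aldol condensation of the enal takes over. The enolate branch may also take the axial position and erode the trans ring fusion. The fallback sets out from 8 and comes back at 13; it answers the enal reactivity problem, not the ring-fusion risk. Cross-metathesis of 8 with methyl acrylate under the conditions of step 5 gives the keto enoate methyl (2E,5S)-5-[(tert-butyldimethylsilyl)oxy]-4,4,8-trimethyl-9-oxoundec-2-enoate F1, which has no aldehyde to self-condense. Treatment with t-BuOK (2 equiv) in THF/t-BuOH then drives a Michael–Dieckmann double cyclisation, pulled to completion by deprotonation of its product, the β-diketone 3β-TBSO-4,4,8,10β-tetramethyl-5α-decalin-7,9-dione F2. O-Triflation at the less hindered C7 oxygen (Tf2O, Et3N, CH2Cl2, −78 °C) gives the vinylogous triflate 3β-TBSO-4,4,8,10β-tetramethyl-9-oxo-5α-decal-7-en-7-yl trifluoromethanesulfonate F3. Palladium-catalysed formate reduction (Pd(OAc)2, PPh3, HCO2H, Et3N, DMF, 60 °C) then gives enone 13.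

2. Step 10. SN2 opening at C11, a neopentyl-type carbon beside quaternary C9, may be slow, so that lithium-ion-promoted rearrangement of the spiro-epoxide to the C11 aldehyde or base-induced isomerisation to an allylic alcohol competes. The fallback sets out from 16 and comes back at 18, with no substitution at C11. Dihydroxylation of 16 from the α face (OsO4 cat., NMO, acetone/H2O) gives the diol 3β-TBSO-4,4,8α,10β-tetramethyl-5α-decalin-9α,11-diol F4. Oxidation of the primary alcohol (SO3·pyridine, DMSO, Et3N) gives the α-hydroxy aldehyde 3β-TBSO-9α-hydroxy-4,4,8α,10β-tetramethyl-5α-decalin-9β-carbaldehyde F5. Wittig methylenation at low temperature (Ph3PCH3Br, KN(SiMe3)2, THF, −78 → 0 °C) then gives 18.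

3. Step 8. The basic ylide may enolise the ketone towards C8 faster than it adds to a carbonyl flanked by quaternary C10 and branched C8, returning 15. The fallback sets out from 15 and comes back at 16 by a Peterson olefination in two operations. The weakly basic organocerium reagent from Me3SiCH2Li and CeCl3 (THF, −78 °C) adds to C9 to give the β-hydroxysilane 3β-TBSO-4,4,8α,10β-tetramethyl-9α-[(trimethylsilyl)methyl]-5α-decalin-9β-ol F6 (either C9 epimer serves). KH in THF then induces syn-elimination to give 16.

**Further compounds**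

F1 | step 6 | methyl (2E,5S)-5-[(tert-butyldimethylsilyl)oxy]-4,4,8-trimethyl-9-oxoundec-2-enoate | CCC(=O)C(C)CC[C@H](O[Si](C)(C)C(C)(C)C)C(C)(C)/C=C/C(=O)OC
F2 | step 6 | 3β-TBSO-4,4,8,10β-tetramethyl-5α-decalin-7,9-dione | CC(C)(C)[Si](C)(C)O[C@H]1CC[C@@]2(C)[C@@H](CC(=O)C(C)C2=O)C1(C)C
F3 | step 6 | 3β-TBSO-4,4,8,10β-tetramethyl-9-oxo-5α-decal-7-en-7-yl trifluoromethanesulfonate | CC(C)(C)[Si](C)(C)O[C@H]1CC[C@@]2(C)[C@@H](CC(OS(=O)(=O)C(F)(F)F)=C(C)C2=O)C1(C)C
F4 | step 10 | 3β-TBSO-4,4,8α,10β-tetramethyl-5α-decalin-9α,11-diol | CC(C)(C)[Si](C)(C)O[C@H]1CC[C@@]2(C)[C@@H](CC[C@@H](C)[C@]2(O)CO)C1(C)C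
F5 | step 10 | 3β-TBSO-9α-hydroxy-4,4,8α,10β-tetramethyl-5α-decalin-9β-carbaldehyde | CC(C)(C)[Si](C)(C)O[C@H]1CC[C@@]2(C)[C@@H](CC[C@@H](C)[C@]2(O)C=O)C1(C)C
F6 | step 8 | 3β-TBSO-4,4,8α,10β-tetramethyl-9α-[(trimethylsilyl)methyl]-5α-decalin-9β-ol | CC(C)(C)[Si](C)(C)O[C@H]1CC[C@@]2(C)[C@@H](CC[C@@H](C)[C@@]2(O)C[Si](C)(C)C)C1(C)C
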